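## Structural features

The target 17 is a 2,3-dihydrobenzofuran neolignan. Ring A (the benzo ring, with an allyl group at C5 and a methoxy group at C7) is fused to the dihydrofuran ring B. C2 of ring B carries ring C (4-hydroxy-3-methoxyphenyl). C3 carries C9, a CH2 group bound through oxygen to ring D (4-allyl-2-methoxyphenyl, the eugenol residue). The only stereocentres are the neighbouring C2 (S, an O-benzylic carbon) and C3 (R, a benzylic carbon), which stand trans on ring B.

The fragile parts are three. The two terminal allyl groups rule out hydrogenation and can migrate to propenyl under metal hydrides or hot base. The free para-hydroxy group of ring C can open ring B through a quinone methide. The electron-rich benzylic ethers do not tolerate strong acid.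

The real difficulty is absolute control at C2 and C3 in a molecule whose only functional groups are ethers, one phenol and two alkenes. The feature exploited is the C2–C3 bond: it joins an O1-bound benzylic CH to a carbon that can carry C9 as an ester for a time. A carbene at C3 on ring A then lies five atoms from the benzylic C–H of an O1–CH2–ring C ether. One C–H insertion makes C2–C3, closes ring B and sets both centres, and the ester afterwards allows C3 to be epimerized and supplies C9.

## Logic of the disconnections

17 ⇒ 16. Only the O–Si bond of the ring C phenol is cut. The phenol has to stay masked until the end because its phenoxide can open ring B. The forward step needs a fluoride source buffered so that the phenoxide is protonated at once.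

16 ⇒ 14 + 15. The C9–O bond to ring D is cut. This removes a whole aryl ring and its allyl group from everything earlier, and 15 is a commodity phenol. The forward step must alkylate a phenol with a β-branched primary alcohol under neutral conditions and without elimination toward C3.

14 ⇒ 12 (through 13). C9 is traced back from the alcohol to the ester oxidation level. The ester is what made C3 acidic, so it is reduced only after C3 is in order. The reducing agent must leave two allyl groups and an aryl silyl ether alone.

12 ⇒ 11. Nothing is cut; the configuration at C3 is changed. The trans ester is the more stable one, so base equilibration through the enolate should deliver it. The demand is that the base touches neither the silyl ether nor C2, and that the enolate does not expel O1.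

11 ⇒ 10. The C2–C3 bond is cut and ring B is opened to an aryldiazoacetate that carries the O1–CH2–ring C ether. This is the largest simplification: a ring, a C–C bond and both stereocentres are traced back to one achiral diazo ester. The forward step needs a chiral divalent rhodium carboxylate that chooses between the two enantiotopic benzylic hydrogens, and the carbene must prefer this C–H over the allyl alkene.

10 ⇒ 9. The C=N2 unit is removed, leaving an arylacetate. Diazo transfer with a sulfonyl azide under amine base is the standard forward step. The base is the reason for choosing a triisopropylsilyl ether: a tert-butyldimethylsilyl ether on this phenol would be at risk with DBU here and again in the epimerization. Its loss would expose a para-hydroxybenzyl aryl ether that fragments.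

9 ⇒ 8 ⇒ 6 ⇒ 5 (through 7). The bond between the benzylic carbon and the ester carbon is cut, leading back to a benzylic chloride and carbon monoxide/methanol. The chloride comes from the alcohol and the alcohol from the aldehyde. This homologation stays neutral to basic throughout. Cyanide displacement with acid solvolysis, or enol ether hydrolysis, would put the acid-labile para-silyloxybenzyl aryl ether at risk. The forward steps must avoid free HCl and avoid palladium hydride migration of the allyl group.

5 ⇒ 4 + 3. The O1–CH2 bond is cut between the ring A phenol and the ring C benzylic alcohol. A redox condensation joins them directly, so the unstable para-silyloxybenzyl bromide and a carbonate base are not needed. The demand is that the hindered but acidic phenol of 4 is alkylated at oxygen.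

3 ⇒ 2 ⇒ 1. The benzylic alcohol is traced back to the aldehyde and the silyl ether to the free phenol. Both forward steps are routine, and going through the aldehyde removes any question of which hydroxyl is silylated.

## Other disconnections considered

Alternative 1: The cut is at C2–ring C and C3–C3a at once, with O1–C2 left for later. In the forward sense the ring C aryllithium A3 would add to the (E)-alkenyl pinacol boronate A2. Pd(OAc)2 with a chiral MandyPhos ligand (zerovalent palladium after reduction) and the ring A bromide A4 would then cause ring C to shift from boron to C2 while ring A is delivered to C3, giving A1.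

- In its favour: three simple pieces are joined in one operation, and C3 is made directly in its final configuration with the C9 oxygen already attached. No epimerization, no ester reduction and no diazo compound are needed. On convergence and on the absence of energetic intermediates it is better than the chosen plan.
- Against it: a β-substituted alkenyl pinacol boronate is a reluctant partner in this manifold and tends toward direct Suzuki–Miyaura coupling. A4 is electron-rich with the bromide flanked by an alkoxy group, and its allyl group offers the arylpalladium a Heck pathway.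
- A structural point also needs attention. Stereoretentive oxidation of A1 would give the carbinol A5, whose C2 oxygen is arranged as in the target. Ring B, however, must be closed by the ring A oxygen attacking C2. An SN2 closure would invert C2 and lead to the cis series. Closure would therefore have to run through the para-oxygenated benzylic cation under acid, with C3 steering to trans. The C2 centre made by the key step would then not be used.
- Step economy: the sequence would be comparable or slightly shorter, but with three orthogonal oxygen protecting groups to handle. The chosen plan rests on a ring closure with direct precedent for this ring system.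

Alternative 2: The cut is at C3–C3a, traced back to a six-membered ring. The enantioenriched flavanone A6 would be treated with PhI(OAc)2 (trivalent iodine), acid and trimethyl orthoformate. The enol ether is iodinated at the carbon next to the carbonyl, the ring A carbon migrates to it, and the pyranone contracts to the trans ester A7.

- In its favour: the trans relationship is delivered in the ring-forming step itself, C2 is brought in from a flavanone, and the key step needs no metal and no diazo compound. In these respects it is equal to or better than the chosen plan.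
- Against it: ring C must be deactivated as a sulfonate so that it does not migrate itself toward an isoflavone. That sulfonate must later be removed under conditions far harsher than a fluoride desilylation.
- Against it: flavanones can lose configuration by reversible ring opening to the chalcone under acid.
- Against it: an allyl group would not survive the iodine oxidant, so a bromide stands in at C5 and a late palladium-catalysed allylation is added.
- Step economy: the route after the key step would contain reduction, etherification, allylation and desulfonylation, so it would be clearly longer than the chosen plan.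

Alternative 3: The cut is at O1–C7a. The bromo alcohol A8, with both stereocentres and ring D already in place, would be cyclized with CuI, 1,10-phenanthroline and Cs2CO3 (monovalent copper) to the methoxymethyl ether A9. Acid would then free the phenol.

- In its favour: the stereocentres are not touched in the ring closure, so there is no cis/trans question at all. The closure is the last skeletal event and no diazo compound is involved. On stereochemical security at the ring-closing stage it is better than the chosen plan.
- Against it: the whole stereochemical burden moves to A8. Its two benzylic centres would have to come from an auxiliary-controlled aldol construction followed by reduction, protection changes and etherification, which should take more steps than the nine that lead to 11 here.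
- Against it: copper-mediated etherification of a secondary alkoxide onto an electron-rich bromide flanked by two substituents needs prolonged heating with carbonate. Allyl-to-propenyl migration and oxidation of the carbinol become real concerns.
- Against it: the final acid treatment meets a para-hydroxybenzylic ether.
- Comparison: the chosen plan closes ring B at low temperature and pays for it with one epimerization step.

Key step: step 8

Assumptions: 5-allyl-2-hydroxy-3-methoxybenzaldehyde (4) is taken as a catalogue compound. The (R)-configured catalyst is assumed to select the benzylic hydrogen that leads to (2S); if the sense proves opposite, the same step would be run with the mirror-image catalyst made from (S)-tert-leucine. Allyl means prop-2-en-1-yl throughout.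

## Route

Step 1
Reactants: 1 vanillin (4-hydroxy-3-methoxybenzaldehyde)
Product: 2 3-methoxy-4-(triisopropylsilyloxy)benzaldehyde
Conditions: i-Pr3SiCl, imidazole, DMF, rt
Reagents that add atoms: chlorotriisopropylsilane, CC(C)[Si](Cl)(C(C)C)C(C)C
Why: Imidazole-promoted silylation of a phenol; the triisopropylsilyl ether is preferred to a tert-butyldimethylsilyl ether because it must survive DBU in steps 7 and 9, where its loss would expose a fragmenting para-hydroxybenzyl ether.

Step 2
Reactants: 2 3-methoxy-4-(triisopropylsilyloxy)benzaldehyde
Product: 3 [3-methoxy-4-(triisopropylsilyloxy)phenyl]methanol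
Conditions: NaBH4, THF/MeOH, 0 °C
Reagents that add atoms: none
Why: Borohydride reduction of an aromatic aldehyde; short exposure at 0 °C should leave the aryl silyl ether intact.

Step 3
Reactants: 4 5-allyl-2-hydroxy-3-methoxybenzaldehyde; 3 [3-methoxy-4-(triisopropylsilyloxy)phenyl]methanol
Product: 5 5-allyl-3-methoxy-2-[3-methoxy-4-(triisopropylsilyloxy)benzyloxy]benzaldehyde
Conditions: PPh3, DIAD, THF, 0 °C to rt
Reagents that add atoms: none
Why: Mitsunobu etherification of a phenol made more acidic by its ortho-formyl group with a primary benzylic alcohol; the neutral conditions avoid both the unstable para-silyloxybenzyl bromide and a carbonate base.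

Step 4
Reactants: 5 5-allyl-3-methoxy-2-[3-methoxy-4-(triisopropylsilyloxy)benzyloxy]benzaldehyde
Product: 6 {5-allyl-3-methoxy-2-[3-methoxy-4-(triisopropylsilyloxy)benzyloxy]phenyl}methanol
Conditions: NaBH4, THF/MeOH, 0 °C
Reagents that add atoms: none
Why: Borohydride reduction of the aldehyde; alkenes, ethers and the silyl ether are inert to it.

Step 5
Reactants: 6 {5-allyl-3-methoxy-2-[3-methoxy-4-(triisopropylsilyloxy)benzyloxy]phenyl}methanol
Product: 8 5-allyl-1-(chloromethyl)-3-methoxy-2-[3-methoxy-4-(triisopropylsilyloxy)benzyloxy]benzene, via benzylic methanesulfonate 7 (not isolated)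
Conditions: MsCl, Et3N, CH2Cl2, 0 °C; then LiCl, DMF, rt
Reagents that add atoms: lithium chloride, [Li+].[Cl-]; methanesulfonyl chloride, CS(=O)(=O)Cl (mesyl group of 7, and a possible source of the chloride in 8)
Why: Sulfonylation of a benzylic alcohol followed by SN2 displacement by chloride; the amine buffer keeps free HCl away from the acid-labile para-silyloxybenzyl aryl ether.

Step 6
Reactants: 8 5-allyl-1-(chloromethyl)-3-methoxy-2-[3-methoxy-4-(triisopropylsilyloxy)benzyloxy]benzene
Product: 9 methyl 2-{5-allyl-3-methoxy-2-[3-methoxy-4-(triisopropylsilyloxy)benzyloxy]phenyl}acetate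
Conditions: PdCl2(PPh3)2 (cat.), CO (1 atm), i-Pr2NEt, MeOH/THF, 50 °C
Reagents that add atoms: carbon monoxide, [C-]#[O+]; methanol, CO
Why: Palladium-catalysed methoxycarbonylation of a benzylic chloride (oxidative addition to zerovalent palladium formed in situ from the divalent palladium precatalyst, CO insertion, methanolysis of the acyl palladium); it adds the one carbon without cyanide and without an acidic solvolysis.

Step 7
Reactants: 9 methyl 2-{5-allyl-3-methoxy-2-[3-methoxy-4-(triisopropylsilyloxy)benzyloxy]phenyl}acetate
Product: 10 methyl 2-{5-allyl-3-methoxy-2-[3-methoxy-4-(triisopropylsilyloxy)benzyloxy]phenyl}-2-diazoacetate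
Conditions: 4-acetamidobenzenesulfonyl azide (p-ABSA), DBU, MeCN, 0 °C to rt
Reagents that add atoms: 4-acetamidobenzenesulfonyl azide, CC(=O)Nc1ccc(cc1)S(=O)(=O)N=[N+]=[N-]
Why: Regitz diazo transfer to an arylacetate enolate, the usual entry to aryldiazoacetates; p-ABSA is among the less hazardous sulfonyl azides, and dry DBU should leave the triisopropylsilyl ether alone.

Step 8
Reactants: 10 methyl 2-{5-allyl-3-methoxy-2-[3-methoxy-4-(triisopropylsilyloxy)benzyloxy]phenyl}-2-diazoacetate
Product: 11 methyl (2S,3R)-5-allyl-7-methoxy-2-[3-methoxy-4-(triisopropylsilyloxy)phenyl]-2,3-dihydrobenzofuran-3-carboxylate (cis)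
Conditions: Rh2(R-PTTL)4 [dirhodium tetrakis(N-phthaloyl-(R)-tert-leucinate)] (1 mol %), toluene, −78 °C, slow addition of 10
Reagents that add atoms: none
Why: Intramolecular C–H insertion of a donor/acceptor rhodium carbene, the known enantioselective route from ortho-benzyloxy aryldiazoacetates to cis 2-aryl-2,3-dihydrobenzofuran-3-carboxylates under chiral dirhodium carboxylates. The divalent rhodium dimer takes N2 from 10 and gives a carbene at C3, which engages the benzylic C–H of the O1–CH2–ring C group in a concerted but asynchronous, hydride-transfer-like three-centre transition state, so that C2–C3 forms as the hydrogen passes to C3. Ring B closes by this 1,5-insertion (C3, C3a, C7a, O1, C2), a five-membered C–C closure through an array that includes the migrating hydrogen. C2 is set by the catalyst: the phthalimido walls of the four (R)-tert-leucinate ligands distinguish the two enantiotopic benzylic hydrogens, and the one leading to (2S) is assumed to be chosen. C3 is set relative to C2 by the transition-state geometry typical of this catalyst class, which places ester and aryl cis; this centre is corrected in step 9, so only the selectivity at C2 has to last. Chemoselectivity is needed against cyclopropanation of an allyl group and against addition to ring C: the allyl group sits meta on ring A and cannot reach the carbene within the molecule, bimolecular events are held back by slow addition at high dilution, and the ether oxygen and the para-silyloxy group make the chosen C–H the most hydridic one within reach. O1 itself cannot trap the carbene, since that would close a four-membered ring.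

Step 9
Reactants: 11 methyl (2S,3R)-5-allyl-7-methoxy-2-[3-methoxy-4-(triisopropylsilyloxy)phenyl]-2,3-dihydrobenzofuran-3-carboxylate (cis)
Product: 12 methyl (2S,3S)-5-allyl-7-methoxy-2-[3-methoxy-4-(triisopropylsilyloxy)phenyl]-2,3-dihydrobenzofuran-3-carboxylate (trans)
Conditions: DBU, toluene, rt to 50 °C
Reagents that add atoms: none
Why: Base-mediated epimerization through the ester enolate at the doubly activated C3; the trans ester avoids the eclipsing of aryl and ester and should dominate at equilibrium, while C2 has no acidic hydrogen and keeps its configuration.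

Step 10
Reactants: 12 methyl (2S,3S)-5-allyl-7-methoxy-2-[3-methoxy-4-(triisopropylsilyloxy)phenyl]-2,3-dihydrobenzofuran-3-carboxylate (trans)
Product: 14 {(2S,3R)-5-allyl-7-methoxy-2-[3-methoxy-4-(triisopropylsilyloxy)phenyl]-2,3-dihydrobenzofuran-3-yl}methanol, via trans aldehyde 13 (not isolated)
Conditions: i-Bu2AlH, CH2Cl2, −78 to 0 °C; aq. potassium sodium tartrate
Reagents that add atoms: none
Why: Aluminium hydride reduction of an ester to the primary alcohol; no base is present, so C3 is not disturbed, and the change of descriptor from 3S to 3R only reflects the new priority of C9.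

Step 11
Reactants: 14 {(2S,3R)-5-allyl-7-methoxy-2-[3-methoxy-4-(triisopropylsilyloxy)phenyl]-2,3-dihydrobenzofuran-3-yl}methanol; 15 eugenol (4-allyl-2-methoxyphenol)
Product: 16 (2S,3R)-5-allyl-3-[(4-allyl-2-methoxyphenoxy)methyl]-7-methoxy-2-[3-methoxy-4-(triisopropylsilyloxy)phenyl]-2,3-dihydrobenzofuran
Conditions: PPh3, DIAD, THF, 0 °C to rt
Reagents that add atoms: none
Why: Mitsunobu etherification of a primary alcohol with a phenol whose pKa (about 10) lies within the usual range; the reaction is at C9, so neither stereocentre is involved.

Step 12
Reactants: 16 (2S,3R)-5-allyl-3-[(4-allyl-2-methoxyphenoxy)methyl]-7-methoxy-2-[3-methoxy-4-(triisopropylsilyloxy)phenyl]-2,3-dihydrobenzofuran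
Product: 17 4-{(2S,3R)-5-allyl-3-[(4-allyl-2-methoxyphenoxy)methyl]-7-methoxy-2,3-dihydrobenzofuran-2-yl}-2-methoxyphenol (target)
Conditions: n-Bu4NF, AcOH, THF, 0 °C
Reagents that add atoms: none
Why: Fluoride cleavage of an aryl silyl ether; acetic acid protonates the phenoxide at once, and even a transient quinone methide opening of ring B would reclose to the trans isomer because C3 is now fixed.

## Compound list

1 | vanillin (4-hydroxy-3-methoxybenzaldehyde) | COc1cc(C=O)ccc1O | starting material
2 | 3-methoxy-4-(triisopropylsilyloxy)benzaldehyde | COc1cc(C=O)ccc1O[Si](C(C)C)(C(C)C)C(C)C | intermediate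
3 | [3-methoxy-4-(triisopropylsilyloxy)phenyl]methanol | COc1cc(CO)ccc1O[Si](C(C)C)(C(C)C)C(C)C | intermediate
4 | 5-allyl-2-hydroxy-3-methoxybenzaldehyde | C=CCc1cc(C=O)c(O)c(OC)c1 | starting material
5 | 5-allyl-3-methoxy-2-[3-methoxy-4-(triisopropylsilyloxy)benzyloxy]benzaldehyde | C=CCc1cc(C=O)c(OCc2ccc(O[Si](C(C)C)(C(C)C)C(C)C)c(OC)c2)c(OC)c1 | intermediate
6 | {5-allyl-3-methoxy-2-[3-methoxy-4-(triisopropylsilyloxy)benzyloxy]phenyl}methanol | C=CCc1cc(CO)c(OCc2ccc(O[Si](C(C)C)(C(C)C)C(C)C)c(OC)c2)c(OC)c1 | intermediate
7 | 5-allyl-3-methoxy-2-[3-methoxy-4-(triisopropylsilyloxy)benzyloxy]benzyl methanesulfonate | C=CCc1cc(COS(C)(=O)=O)c(OCc2ccc(O[Si](C(C)C)(C(C)C)C(C)C)c(OC)c2)c(OC)c1 | intermediate (not isolated)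
8 | 5-allyl-1-(chloromethyl)-3-methoxy-2-[3-methoxy-4-(triisopropylsilyloxy)benzyloxy]benzene | C=CCc1cc(CCl)c(OCc2ccc(O[Si](C(C)C)(C(C)C)C(C)C)c(OC)c2)c(OC)c1 | intermediate
9 | methyl 2-{5-allyl-3-methoxy-2-[3-methoxy-4-(triisopropylsilyloxy)benzyloxy]phenyl}acetate | COC(=O)Cc1cc(CC=C)cc(OC)c1OCc1ccc(O[Si](C(C)C)(C(C)C)C(C)C)c(OC)c1 | intermediate
10 | methyl 2-{5-allyl-3-methoxy-2-[3-methoxy-4-(triisopropylsilyloxy)benzyloxy]phenyl}-2-diazoacetate | COC(=O)C(=[N+]=[N-])c1cc(CC=C)cc(OC)c1OCc1ccc(O[Si](C(C)C)(C(C)C)C(C)C)c(OC)c1 | intermediate
11 | methyl (2S,3R)-5-allyl-7-methoxy-2-[3-methoxy-4-(triisopropylsilyloxy)phenyl]-2,3-dihydrobenzofuran-3-carboxylate (cis) | COC(=O)[C@@H]2c3cc(CC=C)cc(OC)c3O[C@@H]2c2ccc(O[Si](C(C)C)(C(C)C)C(C)C)c(OC)c2 | intermediate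
12 | methyl (2S,3S)-5-allyl-7-methoxy-2-[3-methoxy-4-(triisopropylsilyloxy)phenyl]-2,3-dihydrobenzofuran-3-carboxylate (trans) | COC(=O)[C@H]2c3cc(CC=C)cc(OC)c3O[C@@H]2c2ccc(O[Si](C(C)C)(C(C)C)C(C)C)c(OC)c2 | intermediate
13 | (2S,3S)-5-allyl-7-methoxy-2-[3-methoxy-4-(triisopropylsilyloxy)phenyl]-2,3-dihydrobenzofuran-3-carbaldehyde (trans) | O=C[C@H]2c3cc(CC=C)cc(OC)c3O[C@@H]2c2ccc(O[Si](C(C)C)(C(C)C)C(C)C)c(OC)c2 | intermediate (not isolated)
14 | {(2S,3R)-5-allyl-7-methoxy-2-[3-methoxy-4-(triisopropylsilyloxy)phenyl]-2,3-dihydrobenzofuran-3-yl}methanol | OC[C@H]2c3cc(CC=C)cc(OC)c3O[C@@H]2c2ccc(O[Si](C(C)C)(C(C)C)C(C)C)c(OC)c2 | intermediate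
15 | eugenol (4-allyl-2-methoxyphenol) | C=CCc1ccc(O)c(OC)c1 | starting material
16 | (2S,3R)-5-allyl-3-[(4-allyl-2-methoxyphenoxy)methyl]-7-methoxy-2-[3-methoxy-4-(triisopropylsilyloxy)phenyl]-2,3-dihydrobenzofuran | C=CCc1ccc(OC[C@H]2c3cc(CC=C)cc(OC)c3O[C@@H]2c2ccc(O[Si](C(C)C)(C(C)C)C(C)C)c(OC)c2)c(OC)c1 | intermediate
17 | 4-{(2S,3R)-5-allyl-3-[(4-allyl-2-methoxyphenoxy)methyl]-7-methoxy-2,3-dihydrobenzofuran-2-yl}-2-methoxyphenol | C=CCc1ccc(OC[C@H]2c3cc(CC=C)cc(OC)c3O[C@@H]2c2ccc(O)c(OC)c2)c(OC)c1 | target

## Step count and risks

Total step count: 12. Longest linear sequence: 12 steps (1 to 17; 4 and 15 enter unmodified).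

Least certain steps:

Step 8 (key step). Enantiotopic discrimination may be eroded. The doubly oxygenated benzylic C–H is hydridic enough for hydride transfer to run ahead of C–C closure. The methoxy group at C7, next to the ether oxygen, also twists the benzyloxy group out of its usual conformation. Bimolecular cyclopropanation of an allyl group is the main competing process if addition is too fast. The fallback moves control from the catalyst to an auxiliary and sets out from 9.
- LiOH in THF/water at 0 °C would give the arylacetic acid F1.
- Carbodiimide/DMAP esterification with (S)-2-hydroxy-1-(pyrrolidin-1-yl)propan-1-one would give the lactamide ester F2 (the mirror-image auxiliary would be taken if the sense required it).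
- p-ABSA/DBU would give the diazo ester F3.
- Insertion with the matched enantiomer of dirhodium tetrakis[N-(4-dodecylphenylsulfonyl)prolinate] (divalent rhodium) under combined auxiliary and catalyst control should favour the trans auxiliary ester F4. Any cis isomer would be equilibrated with DBU.
- LiBH4 in THF would reduce F4 to 14, where the route is rejoined.

Step 3. The phenol of 4 is flanked on both sides, and the electron-rich benzylic oxyphosphonium ion may ionize. Sluggish coupling or C-alkylation could result. The fallback sets out from 3: PPh3/CBr4 in CH2Cl2 at 0 °C would give the benzylic bromide F5, used at once with 4 and K2CO3 in acetone (Williamson ether synthesis). It returns at 5.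

Step 6. Methanolysis of the activated benzylic chloride may compete with oxidative addition. Palladium hydride formed in the catalytic cycle may move an allyl double bond into conjugation. The fallback reverses the polarity and sets out from 8: Mg in dilute THF at 0 °C would give the benzylic Grignard reagent F6, which would be added to excess methyl chloroformate at −78 °C. It returns at 9.

Step 9. The C3 enolate may expel O1 (E1cB opening of ring B to a diarylacrylate that does not readily reclose). Traces of water with DBU may remove the silyl group and open the way to scrambling at C2. The fallback epimerizes at the aldehyde level, where much weaker base is enough, and sets out from 11. i-Bu2AlH (one equivalent, −78 °C, toluene) would give the cis aldehyde F7. Et3N in CH2Cl2 would equilibrate it to 13, and NaBH4 would give 14, where the route is rejoined.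

Step 11. The oxyphosphonium ion at C9 may eliminate toward the benzylic C3–H, and the weakly acidic phenol may be slow to protonate the betaine. The fallback is a two-stage Williamson etherification from 14. MsCl/Et3N would give the primary methanesulfonate F8, which would be displaced with 15 and Cs2CO3 in DMF at moderate temperature. It returns at 16.

## Further compounds

F1 | step 8 | 2-{5-allyl-3-methoxy-2-[3-methoxy-4-(triisopropylsilyloxy)benzyloxy]phenyl}acetic acid | OC(=O)Cc1cc(CC=C)cc(OC)c1OCc1ccc(O[Si](C(C)C)(C(C)C)C(C)C)c(OC)c1
F2 | step 8 | (S)-1-oxo-1-(pyrrolidin-1-yl)propan-2-yl 2-{5-allyl-3-methoxy-2-[3-methoxy-4-(triisopropylsilyloxy)benzyloxy]phenyl}acetate | C[C@H](OC(=O)Cc1cc(CC=C)cc(OC)c1OCc1ccc(O[Si](C(C)C)(C(C)C)C(C)C)c(OC)c1)C(=O)N1CCCC1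
F3 | step 8 | (S)-1-oxo-1-(pyrrolidin-1-yl)propan-2-yl 2-{5-allyl-3-methoxy-2-[3-methoxy-4-(triisopropylsilyloxy)benzyloxy]phenyl}-2-diazoacetate | C[C@H](OC(=O)C(=[N+]=[N-])c1cc(CC=C)cc(OC)c1OCc1ccc(O[Si](C(C)C)(C(C)C)C(C)C)c(OC)c1)C(=O)N1CCCC1
F4 | step 8 | (S)-1-oxo-1-(pyrrolidin-1-yl)propan-2-yl (2S,3S)-5-allyl-7-methoxy-2-[3-methoxy-4-(triisopropylsilyloxy)phenyl]-2,3-dihydrobenzofuran-3-carboxylate (trans) | C[C@H](OC(=O)[C@H]2c3cc(CC=C)cc(OC)c3O[C@@H]2c2ccc(O[Si](C(C)C)(C(C)C)C(C)C)c(OC)c2)C(=O)N1CCCC1
F5 | step 3 | 4-(bromomethyl)-2-methoxy-1-(triisopropylsilyloxy)benzene | BrCc1ccc(O[Si](C(C)C)(C(C)C)C(C)C)c(OC)c1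
F6 | step 6 | {5-allyl-3-methoxy-2-[3-methoxy-4-(triisopropylsilyloxy)benzyloxy]benzyl}magnesium chloride | C=CCc1cc(C[Mg]Cl)c(OCc2ccc(O[Si](C(C)C)(C(C)C)C(C)C)c(OC)c2)c(OC)c1
F7 | step 9 | (2S,3R)-5-allyl-7-methoxy-2-[3-methoxy-4-(triisopropylsilyloxy)phenyl]-2,3-dihydrobenzofuran-3-carbaldehyde (cis) | O=C[C@@H]2c3cc(CC=C)cc(OC)c3O[C@@H]2c2ccc(O[Si](C(C)C)(C(C)C)C(C)C)c(OC)c2
F8 | step 11 | {(2S,3R)-5-allyl-7-methoxy-2-[3-methoxy-4-(triisopropylsilyloxy)phenyl]-2,3-dihydrobenzofuran-3-yl}methyl methanesulfonate | CS(=O)(=O)OC[C@H]2c3cc(CC=C)cc(OC)c3O[C@@H]2c2ccc(O[Si](C(C)C)(C(C)C)C(C)C)c(OC)c2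
A1 | alternative 1 | syn pinacol boronate: 2-{2-[5-allyl-3-methoxy-2-(methoxymethoxy)phenyl]-3-(tert-butyldimethylsilyloxy)-1-[3-methoxy-4-(triisopropylsilyloxy)phenyl]propyl}-4,4,5,5-tetramethyl-1,3,2-dioxaborolane | CC(C)(C)[Si](C)(C)OC[C@H]([C@H](B1OC(C)(C)C(C)(C)O1)c1ccc(O[Si](C(C)C)(C(C)C)C(C)C)c(OC)c1)c1cc(CC=C)cc(OC)c1OCOC
A2 | alternative 1 | (E)-tert-butyldimethyl{[3-(4,4,5,5-tetramethyl-1,3,2-dioxaborolan-2-yl)allyl]oxy}silane | CC(C)(C)[Si](C)(C)OC/C=C/B1OC(C)(C)C(C)(C)O1
A3 | alternative 1 | [3-methoxy-4-(triisopropylsilyloxy)phenyl]lithium | [Li]c1ccc(O[Si](C(C)C)(C(C)C)C(C)C)c(OC)c1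
A4 | alternative 1 | 5-allyl-1-bromo-3-methoxy-2-(methoxymethoxy)benzene | C=CCc1cc(Br)c(OCOC)c(OC)c1
A5 | alternative 1 | syn 2-[5-allyl-3-methoxy-2-(methoxymethoxy)phenyl]-3-(tert-butyldimethylsilyloxy)-1-[3-methoxy-4-(triisopropylsilyloxy)phenyl]propan-1-ol | CC(C)(C)[Si](C)(C)OC[C@H]([C@H](O)c1ccc(O[Si](C(C)C)(C(C)C)C(C)C)c(OC)c1)c1cc(CC=C)cc(OC)c1OCOC
A6 | alternative 2 | (2S)-6-bromo-8-methoxy-2-[3-methoxy-4-(methylsulfonyloxy)phenyl]chroman-4-one | COc1cc(Br)cc2c1O[C@@H](CC2=O)c1ccc(OS(C)(=O)=O)c(OC)c1
A7 | alternative 2 | methyl (2S,3S)-5-bromo-7-methoxy-2-[3-methoxy-4-(methylsulfonyloxy)phenyl]-2,3-dihydrobenzofuran-3-carboxylate (trans) | COC(=O)[C@H]2c3cc(Br)cc(OC)c3O[C@@H]2c2ccc(OS(C)(=O)=O)c(OC)c2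
A8 | alternative 3 | 3-(4-allyl-2-methoxyphenoxy)-2-(5-allyl-2-bromo-3-methoxyphenyl)-1-[3-methoxy-4-(methoxymethoxy)phenyl]propan-1-ol, configured as in the target | C=CCc1ccc(OC[C@@H](c3cc(CC=C)cc(OC)c3Br)[C@H](O)c2ccc(OCOC)c(OC)c2)c(OC)c1
A9 | alternative 3 | (2S,3R)-5-allyl-3-[(4-allyl-2-methoxyphenoxy)methyl]-7-methoxy-2-[3-methoxy-4-(methoxymethoxy)phenyl]-2,3-dihydrobenzofuran | C=CCc1ccc(OC[C@H]2c3cc(CC=C)cc(OC)c3O[C@@H]2c2ccc(OCOC)c(OC)c2)c(OC)c1
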